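**Retrosynthetic overview**

1. Numbering: lactone C1–C5, chain C6–C16, tetrahydropyran O/C17–C21, propenyl C22–C24. Last bond C15–C16: Nozaki–Hiyama–Kishi coupling of a C16 aldehyde (tetrahydropyran fragment) with a C1–C15 dienyl iodide, which sets C16; no protecting groups remain after the ring closure.
2. C1–C15 dienyl iodide: Takai olefination (C15) of an enal made by Heck coupling (C7–C8) of a Z-vinyl iodide (C8–C14) with (S)-6-vinyl-5,6-dihydropyran-2-one.
3. Tetrahydropyran (key step, C17–O–C21 bond): palladium-catalysed decarboxylative cycloetherification of the C19/C21 cyclic carbonate by the free C17 hydroxyl, with net retention at C21. The all-syn C19–C21 triad comes from an Ipc-boron aldol and a Narasaka–Prasad reduction; C17 comes from the chiral pool.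
4. C8–C14 piece: Evans alkylation (C10) with ethyl 4-bromo-3-methylbut-2-enoate, then Stork–Zhao olefination (Z-C8=C9).
5. Ring order: the tetrahydropyran and the lactone (Brown allylation, acryloylation, ring-closing metathesis) are each closed in their own branch before the fragments are joined.

Assumption 1: the target is taken exactly as drawn, i.e. 5S,10R,16S,17R,19S,20R,21R with 2Z,6E,8Z,12E,14E,22E double bonds.

Assumption 2: the facial sense of the Ipc-boron aldol in step 2 is taken to parallel Brown allylboration (the reagent from (−)-α-pinene attacks the aldehyde Re face); if the adduct proved to be the antipodal syn isomer, the reagent from (+)-α-pinene would be used with nothing else changed.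

(Ipc = isopinocampheyl.)

**Route**

Step 1
Reactants: 1 methyl 2-[(4R)-2,2-dimethyl-1,3-dioxolan-4-yl]acetate
Product: 2 2-[(4R)-2,2-dimethyl-1,3-dioxolan-4-yl]acetaldehyde
Conditions: i-Bu2AlH (1.05 equiv), CH2Cl2, −78 °C; MeOH, then aq. potassium sodium tartrate
Reagents that add atoms: none
Why: Low-temperature DIBAL-H half-reduction of an ester (the aluminium hemiacetal survives until work-up) leaves the dioxolane stereocenter, the future C17 from the chiral pool, untouched.

Step 2
Reactants: 2 2-[(4R)-2,2-dimethyl-1,3-dioxolan-4-yl]acetaldehyde; 3 (4E)-hex-4-en-3-one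
Product: 4 (2E,5R,6S)-7-[(4R)-2,2-dimethyl-1,3-dioxolan-4-yl]-6-hydroxy-5-methylhept-2-en-4-one
Conditions: (+)-Ipc2BOTf (from (−)-α-pinene), i-Pr2NEt, CH2Cl2, −78 °C with 3; then 2, −78 → −20 °C; H2O2, MeOH, aq. NaH2PO4/Na2HPO4 (pH 7)
Reagents that add atoms: none
Why: Paterson-type reagent-controlled boron aldol reaction, in which the enone can only be enolised on its ethyl side, the Z-enol borinate reacts through a Zimmerman–Traxler chair to give the 5,6-syn relationship, and the Ipc ligands direct it to the Re face of the aldehyde so that C19 is S and C20 is R, the minor diastereomers being separable because the aldehyde is enantiopure.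

Step 3
Reactants: 4 (2E,5R,6S)-7-[(4R)-2,2-dimethyl-1,3-dioxolan-4-yl]-6-hydroxy-5-methylhept-2-en-4-one
Product: 5 (2E,4R,5R,6S)-7-[(4R)-2,2-dimethyl-1,3-dioxolan-4-yl]-5-methylhept-2-ene-4,6-diol
Conditions: Et2BOMe, THF/MeOH (4:1), −78 °C; NaBH4; AcOH, then MeOH azeotrope
Reagents that add atoms: none
Why: Narasaka–Prasad reduction, in which external hydride attacks the boron chelate of the β-hydroxy enone axially in a 1,2-sense and gives the 4,6-syn diol, setting C21 (4R) and completing the all-syn C19–C21 triad.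

Step 4
Reactants: 5 (2E,4R,5R,6S)-7-[(4R)-2,2-dimethyl-1,3-dioxolan-4-yl]-5-methylhept-2-ene-4,6-diol
Product: 6 (4S,5R,6R)-4-{[(4R)-2,2-dimethyl-1,3-dioxolan-4-yl]methyl}-5-methyl-6-[(1E)-prop-1-en-1-yl]-1,3-dioxan-2-one
Conditions: 1,1'-carbonyldiimidazole, DMAP (cat.), toluene, 80 °C
Reagents that add atoms: 1,1'-carbonyldiimidazole, O=C(n1ccnc1)n1ccnc1
Why: Cyclic carbonate formation from a syn-1,3-diol by acyl transfer breaks no bond to a stereocenter, masks the C19 hydroxyl and turns the allylic C21–O bond into a leaving group.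

Step 5
Reactants: 6 (4S,5R,6R)-4-{[(4R)-2,2-dimethyl-1,3-dioxolan-4-yl]methyl}-5-methyl-6-[(1E)-prop-1-en-1-yl]-1,3-dioxan-2-one
Product: 7 (4S,5R,6R)-4-[(2R)-2,3-dihydroxypropyl]-5-methyl-6-[(1E)-prop-1-en-1-yl]-1,3-dioxan-2-one
Conditions: AcOH/H2O (4:1), 40 °C
Reagents that add atoms: none
Why: Acid-catalysed acetonide hydrolysis is selective because the cyclic carbonate is stable to aqueous acetic acid, and it frees the C17 hydroxyl that will act as the nucleophile.

Step 6
Reactants: 7 (4S,5R,6R)-4-[(2R)-2,3-dihydroxypropyl]-5-methyl-6-[(1E)-prop-1-en-1-yl]-1,3-dioxan-2-one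
Product: 8 (2R,3R,4S,6R)-6-(hydroxymethyl)-3-methyl-2-[(1E)-prop-1-en-1-yl]oxan-4-ol
Conditions: Pd2(dba)3 (2.5 mol %), DPEphos (6 mol %), THF (0.02 M), 0 °C → rt
Reagents that add atoms: none
Why: Proposed new method: zerovalent palladium ionises the allylic C21–O bond of the six-membered cyclic carbonate with inversion, CO2 is lost, the C19 alkoxide so formed takes the proton of the C17 hydroxyl, and that oxygen attacks the η3-allyl terminus C21 anti to palladium, so C21 keeps its configuration by double inversion (2,6-cis ring, E-propenyl from the syn,syn-allyl) whatever the chair preference of the axial methyl and hydroxyl; the closest known reaction types are the Tsuji–Trost decarboxylative allylic etherification of acyclic allyl carbonates and the palladium-catalysed decarboxylative opening of 4-vinyl-1,3-dioxan-2-ones, neither shown with a 1,3-diol carbonate as internal electrophile and a remote free hydroxyl as nucleophile.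

Step 7
Reactants: 8 (2R,3R,4S,6R)-6-(hydroxymethyl)-3-methyl-2-[(1E)-prop-1-en-1-yl]oxan-4-ol
Product: 9 (2R,4S,5R,6R)-4-hydroxy-5-methyl-6-[(1E)-prop-1-en-1-yl]oxane-2-carbaldehyde
Conditions: TEMPO (10 mol %), PhI(OAc)2, CH2Cl2, rt
Reagents that add atoms: none
Why: TEMPO/PhI(OAc)2 oxidation (Piancatelli–Margarita conditions) takes the primary alcohol in the presence of the hindered axial secondary alcohol and stops at the aldehyde, whose C17 centre already sits in the more stable 2,6-cis arrangement.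

Step 8
Reactants: 10 acrolein (prop-2-enal)
Product: 11 (3S)-hexa-1,5-dien-3-ol
Conditions: (−)-Ipc2B(allyl) (from (+)-α-pinene), Et2O, −78 °C; then NaOH, H2O2
Reagents that add atoms: (−)-B-allyldiisopinocampheylborane, C=CCB([C@@H]1C[C@@H]2C[C@H]([C@H]1C)C2(C)C)[C@@H]1C[C@@H]2C[C@H]([C@H]1C)C2(C)C
Why: Brown asymmetric allylboration proceeds through a chair transition state in which the Ipc groups direct allyl transfer to the Si face of acrolein, setting C5 as S.

Step 9
Reactants: 11 (3S)-hexa-1,5-dien-3-ol; 12 acryloyl chloride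
Product: 13 (3S)-hexa-1,5-dien-3-yl prop-2-enoate
Conditions: Et3N, DMAP (cat.), CH2Cl2, 0 °C
Reagents that add atoms: none
Why: Standard acylation (nucleophilic acyl substitution) of a secondary alcohol occurs at oxygen with retention at C5.

Step 10
Reactants: 13 (3S)-hexa-1,5-dien-3-yl prop-2-enoate
Product: 14 (6S)-6-ethenyl-5,6-dihydro-2H-pyran-2-one
Conditions: second-generation Grubbs catalyst [RuCl2(=CHPh)(H2IMes)(PCy3)] (5 mol %), CH2Cl2 (0.005 M), 40 °C
Reagents that add atoms: none
Why: Ring-closing metathesis, in which the ruthenium carbene loads on the unhindered allyl terminus and closes the six-membered unsaturated lactone on the acrylate faster than the strained butenolide alternative, leaving the vinyl group.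

Step 11
Reactants: 15 (4S)-4-benzyl-3-propanoyl-1,3-oxazolidin-2-one; 16 ethyl (2E)-4-bromo-3-methylbut-2-enoate
Product: 17 ethyl (2E,5R)-6-[(4S)-4-benzyl-2-oxo-1,3-oxazolidin-3-yl]-3,5-dimethyl-6-oxohex-2-enoate
Conditions: NaN(SiMe3)2, THF, −78 °C; then 16, −78 → −40 °C
Reagents that add atoms: none
Why: Evans asymmetric alkylation, in which the chelated Z-sodium enolate is alkylated by the allylic bromide (SN2, the β-methyl group disfavouring conjugate addition) on the face opposite the benzyl group, setting C10 as R.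

Step 12
Reactants: 17 ethyl (2E,5R)-6-[(4S)-4-benzyl-2-oxo-1,3-oxazolidin-3-yl]-3,5-dimethyl-6-oxohex-2-enoate
Product: 18 ethyl (2E,5R)-6-hydroxy-3,5-dimethylhex-2-enoate
Conditions: LiBH4, H2O (1 equiv), Et2O, 0 °C
Reagents that add atoms: none
Why: Reductive cleavage of the Evans auxiliary with LiBH4 reduces the activated imide carbonyl much faster than the conjugated ethyl ester and does not touch C10.

Step 13
Reactants: 18 ethyl (2E,5R)-6-hydroxy-3,5-dimethylhex-2-enoate
Product: 19 ethyl (2E,5R)-3,5-dimethyl-6-oxohex-2-enoate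
Conditions: Dess–Martin periodinane, CH2Cl2, 0 °C → rt; used at once
Reagents that add atoms: none
Why: Dess–Martin oxidation is neutral and fast and gives the α-methyl aldehyde without epimerisation at C10.

Step 14
Reactants: 19 ethyl (2E,5R)-3,5-dimethyl-6-oxohex-2-enoate
Product: 20 ethyl (2E,5R,6Z)-7-iodo-3,5-dimethylocta-2,6-dienoate
Conditions: EtPPh3I, n-BuLi, THF; I2, −78 °C; NaN(SiMe3)2, −78 °C; then 19, −78 → −20 °C
Reagents that add atoms: ethyltriphenylphosphonium iodide, CC[P+](c1ccccc1)(c1ccccc1)c1ccccc1.[I-]; iodine, II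
Why: Stork–Zhao variant of the Wittig reaction, in which the non-stabilised α-iodo ylide forms the cis-oxaphosphetane kinetically and hence the Z-iodoalkene (C8=C9), the ester being inert to the ylide.

Step 15
Reactants: 20 ethyl (2E,5R,6Z)-7-iodo-3,5-dimethylocta-2,6-dienoate
Product: 21 (2E,5R,6Z)-7-iodo-3,5-dimethylocta-2,6-dien-1-ol
Conditions: i-Bu2AlH (2.2 equiv), CH2Cl2, −78 °C; aq. potassium sodium tartrate
Reagents that add atoms: none
Why: DIBAL-H reduction of the enoate to the allylic alcohol (1,2-reduction) leaves the vinyl iodide and both alkene geometries untouched.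

Step 16
Reactants: 21 (2E,5R,6Z)-7-iodo-3,5-dimethylocta-2,6-dien-1-ol
Product: 22 (2E,5R,6Z)-7-iodo-3,5-dimethylocta-2,6-dienal
Conditions: MnO2, CH2Cl2, rt
Reagents that add atoms: none
Why: MnO2 oxidation is selective for allylic alcohols and gives the E-enal without isomerisation.

Step 17
Reactants: 22 (2E,5R,6Z)-7-iodo-3,5-dimethylocta-2,6-dienal; 14 (6S)-6-ethenyl-5,6-dihydro-2H-pyran-2-one
Product: 23 (2E,5R,6Z,8E)-3,5,7-trimethyl-9-[(2S)-6-oxo-3,6-dihydro-2H-pyran-2-yl]nona-2,6,8-trienal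
Conditions: Pd(OAc)2 (10 mol %), n-Bu4NCl, NaHCO3, DMF, 40 °C
Reagents that add atoms: none
Why: Heck reaction under ligand-free Jeffery conditions, in which oxidative addition keeps the Z-iodoalkene geometry and syn-insertion at the terminal vinyl carbon followed by syn-β-hydride elimination gives the 6E,8Z-diene, the mild NaHCO3 base sparing the lactone.

Step 18
Reactants: 23 (2E,5R,6Z,8E)-3,5,7-trimethyl-9-[(2S)-6-oxo-3,6-dihydro-2H-pyran-2-yl]nona-2,6,8-trienal
Product: 24 (6S)-6-[(1E,3Z,5R,7E,9E)-10-iodo-3,5,7-trimethyldeca-1,3,7,9-tetraen-1-yl]-5,6-dihydro-2H-pyran-2-one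
Conditions: CrCl2, CHI3, THF/1,4-dioxane, 0 °C → rt
Reagents that add atoms: iodoform, IC(I)I
Why: Takai olefination, in which the geminal dichromium species adds to the aldehyde and eliminates to the E-iodoalkene (C14=C15) while being inert to the lactone.

Step 19
Reactants: 24 (6S)-6-[(1E,3Z,5R,7E,9E)-10-iodo-3,5,7-trimethyldeca-1,3,7,9-tetraen-1-yl]-5,6-dihydro-2H-pyran-2-one; 9 (2R,4S,5R,6R)-4-hydroxy-5-methyl-6-[(1E)-prop-1-en-1-yl]oxane-2-carbaldehyde
Product: 25 (6S)-6-[(1E,3Z,5R,7E,9E,11S)-11-hydroxy-11-[(2R,4S,5R,6R)-4-hydroxy-5-methyl-6-[(1E)-prop-1-en-1-yl]oxan-2-yl]-3,5,7-trimethylundeca-1,3,7,9-tetraen-1-yl]-5,6-dihydro-2H-pyran-2-one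
Conditions: CrCl2, NiCl2 (2 mol %), Kishi-type chiral oxazoline–sulfonamide ligand (antipode matched with the Felkin sense), Et3N, THF, rt
Reagents that add atoms: none
Why: Nozaki–Hiyama–Kishi coupling, in which the alkenylchromium reagent adds only to the aldehyde and the Felkin–Anh preference of the α-alkoxy aldehyde (attack anti to the ring C17–O bond), reinforced by the chiral ligand, gives Si-face addition and hence the 16S carbinol anti to C17–O, with the free hydroxyl and the lactone tolerated.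

**Compound list**

1 | methyl 2-[(4R)-2,2-dimethyl-1,3-dioxolan-4-yl]acetate | COC(=O)C[C@@H]1COC(C)(C)O1 | starting material
2 | 2-[(4R)-2,2-dimethyl-1,3-dioxolan-4-yl]acetaldehyde | O=CC[C@@H]1COC(C)(C)O1 | intermediate
3 | (4E)-hex-4-en-3-one | C/C=C/C(=O)CC | starting material
4 | (2E,5R,6S)-7-[(4R)-2,2-dimethyl-1,3-dioxolan-4-yl]-6-hydroxy-5-methylhept-2-en-4-one | C/C=C/C(=O)[C@H](C)[C@@H](O)C[C@@H]1COC(C)(C)O1 | intermediate
5 | (2E,4R,5R,6S)-7-[(4R)-2,2-dimethyl-1,3-dioxolan-4-yl]-5-methylhept-2-ene-4,6-diol | C/C=C/[C@@H](O)[C@H](C)[C@@H](O)C[C@@H]1COC(C)(C)O1 | intermediate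
6 | (4S,5R,6R)-4-{[(4R)-2,2-dimethyl-1,3-dioxolan-4-yl]methyl}-5-methyl-6-[(1E)-prop-1-en-1-yl]-1,3-dioxan-2-one | C/C=C/[C@H]1OC(=O)O[C@@H](C[C@@H]2COC(C)(C)O2)[C@H]1C | intermediate
7 | (4S,5R,6R)-4-[(2R)-2,3-dihydroxypropyl]-5-methyl-6-[(1E)-prop-1-en-1-yl]-1,3-dioxan-2-one | C/C=C/[C@H]1OC(=O)O[C@@H](C[C@@H](O)CO)[C@H]1C | intermediate
8 | (2R,3R,4S,6R)-6-(hydroxymethyl)-3-methyl-2-[(1E)-prop-1-en-1-yl]oxan-4-ol | C/C=C/[C@H]1O[C@@H](CO)C[C@H](O)[C@H]1C | intermediate
9 | (2R,4S,5R,6R)-4-hydroxy-5-methyl-6-[(1E)-prop-1-en-1-yl]oxane-2-carbaldehyde | C/C=C/[C@H]1O[C@@H](C=O)C[C@H](O)[C@H]1C | intermediate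
10 | acrolein (prop-2-enal) | C=CC=O | starting material
11 | (3S)-hexa-1,5-dien-3-ol | C=CC[C@@H](C=C)O | intermediate
12 | acryloyl chloride | C=CC(=O)Cl | starting material
13 | (3S)-hexa-1,5-dien-3-yl prop-2-enoate | C=CC[C@@H](C=C)OC(=O)C=C | intermediate
14 | (6S)-6-ethenyl-5,6-dihydro-2H-pyran-2-one | C=C[C@@H]1CC=CC(=O)O1 | intermediate
15 | (4S)-4-benzyl-3-propanoyl-1,3-oxazolidin-2-one | CCC(=O)N1[C@@H](Cc2ccccc2)COC1=O | starting material
16 | ethyl (2E)-4-bromo-3-methylbut-2-enoate (E isomer) | CCOC(=O)/C=C(\C)CBr | starting material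
17 | ethyl (2E,5R)-6-[(4S)-4-benzyl-2-oxo-1,3-oxazolidin-3-yl]-3,5-dimethyl-6-oxohex-2-enoate | CCOC(=O)/C=C(\C)C[C@@H](C)C(=O)N1[C@@H](Cc2ccccc2)COC1=O | intermediate
18 | ethyl (2E,5R)-6-hydroxy-3,5-dimethylhex-2-enoate | CCOC(=O)/C=C(\C)C[C@@H](C)CO | intermediate
19 | ethyl (2E,5R)-3,5-dimethyl-6-oxohex-2-enoate | CCOC(=O)/C=C(\C)C[C@@H](C)C=O | intermediate
20 | ethyl (2E,5R,6Z)-7-iodo-3,5-dimethylocta-2,6-dienoate | CCOC(=O)/C=C(\C)C[C@@H](C)/C=C(C)\I | intermediate
21 | (2E,5R,6Z)-7-iodo-3,5-dimethylocta-2,6-dien-1-ol | OC/C=C(\C)C[C@@H](C)/C=C(C)\I | intermediate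
22 | (2E,5R,6Z)-7-iodo-3,5-dimethylocta-2,6-dienal | O=C/C=C(\C)C[C@@H](C)/C=C(C)\I | intermediate
23 | (2E,5R,6Z,8E)-3,5,7-trimethyl-9-[(2S)-6-oxo-3,6-dihydro-2H-pyran-2-yl]nona-2,6,8-trienal | O=C/C=C(\C)C[C@@H](C)/C=C(C)\C=C\[C@@H]1CC=CC(=O)O1 | intermediate
24 | (6S)-6-[(1E,3Z,5R,7E,9E)-10-iodo-3,5,7-trimethyldeca-1,3,7,9-tetraen-1-yl]-5,6-dihydro-2H-pyran-2-one | I/C=C/C=C(\C)C[C@@H](C)/C=C(C)\C=C\[C@@H]1CC=CC(=O)O1 | intermediate
25 | (6S)-6-[(1E,3Z,5R,7E,9E,11S)-11-hydroxy-11-[(2R,4S,5R,6R)-4-hydroxy-5-methyl-6-[(1E)-prop-1-en-1-yl]oxan-2-yl]-3,5,7-trimethylundeca-1,3,7,9-tetraen-1-yl]-5,6-dihydro-2H-pyran-2-one | C/C=C/[C@H]1O[C@@H]([C@@H](O)/C=C/C=C(\C)C[C@@H](C)/C=C(C)\C=C\[C@@H]2CC=CC(=O)O2)C[C@H](O)[C@H]1C | target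

**Step count and risks**

Total step count: 19. Longest linear sequence: 9 steps (steps 11–19, from 15 and 16 to 25).

The three steps most likely to fail are steps 6, 17 and 19.

Step 6 (the proposed new cycloetherification). The zwitterion may instead fragment by β-carbon elimination to a dienal (known for 4-vinyl-1,3-dioxan-2-ones), lose a β-hydrogen to give a diene, or the carbonate may migrate to the C17/C19 diol before ionisation. The fallback uses known chemistry and sets out from diol 5. Aqueous acetic acid removes the acetonide to give (2R,4S,5R,6R,7E)-5-methylnon-7-ene-1,2,4,6-tetraol F1. Catalytic Re2O7 in CH2Cl2 (dehydrative allylic-alcohol cyclisation through the perrhenate ester and allyl cation, under thermodynamic control) then ionises only the allylic C21 hydroxyl, and the C17 hydroxyl closes the ring. The isomer with both large substituents equatorial is expected to be the stable one, and the route is rejoined at 8. The approach changes from stereospecific π-allylpalladium substitution to reversible cationic ring closure.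

Step 17 (Heck coupling). The vinyl lactone is an allylic ester that zerovalent palladium can ionise, and base can open the dihydropyranone to a dienoic acid. The fallback sets out from lactone 14. Cross-metathesis with vinylboronic acid pinacol ester (second-generation Hoveyda–Grubbs catalyst, RuCl2(=CH-C6H4-2-OiPr)(H2IMes), CH2Cl2, 40 °C) gives (6S)-6-[(E)-2-(4,4,5,5-tetramethyl-1,3,2-dioxaborolan-2-yl)ethenyl]-5,6-dihydro-2H-pyran-2-one F2. This is joined to iodide 22 by Suzuki–Miyaura coupling at room temperature (Pd(PPh3)4, TlOEt, THF/H2O), with retention of both alkene geometries, and the route is rejoined at 23. The approach changes from C–H vinylation to a boron-based cross-coupling run near neutrality.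

Step 19 (Nozaki–Hiyama–Kishi coupling). The addition may give a poor C16 ratio if the ligand and the substrate bias do not reinforce each other. The fallback sets out from aldehyde 9 and iodide 24. Ligand-free coupling (CrCl2, NiCl2 cat., DMSO) gives 25 mixed with its C16 epimer, (6S)-6-[(1E,3Z,5R,7E,9E,11R)-11-hydroxy-11-[(2R,4S,5R,6R)-4-hydroxy-5-methyl-6-[(1E)-prop-1-en-1-yl]oxan-2-yl]-3,5,7-trimethylundeca-1,3,7,9-tetraen-1-yl]-5,6-dihydro-2H-pyran-2-one F3. MnO2 oxidises only the dienylic C16 alcohol of the mixture to (6S)-6-[(1E,3Z,5R,7E,9E)-11-[(2R,4S,5R,6R)-4-hydroxy-5-methyl-6-[(1E)-prop-1-en-1-yl]oxan-2-yl]-3,5,7-trimethyl-11-oxoundeca-1,3,7,9-tetraen-1-yl]-5,6-dihydro-2H-pyran-2-one F4. Corey–Bakshi–Shibata reduction (Me-CBS oxazaborolidine, catecholborane, −78 °C, the catalyst antipode that delivers hydride to the Re face of the C16 carbonyl) then returns the route at 25. The approach changes from setting C16 in the C–C bond formation to setting it by catalyst-controlled ketone reduction.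

**Further compounds**

F1 | step 6 | (2R,4S,5R,6R,7E)-5-methylnon-7-ene-1,2,4,6-tetraol | OC[C@H](O)C[C@H](O)[C@@H](C)[C@H](O)/C=C/C
F2 | step 17 | (6S)-6-[(E)-2-(4,4,5,5-tetramethyl-1,3,2-dioxaborolan-2-yl)ethenyl]-5,6-dihydro-2H-pyran-2-one | CC1(C)OB(/C=C/[C@@H]2CC=CC(=O)O2)OC1(C)C
F3 | step 19 | (6S)-6-[(1E,3Z,5R,7E,9E,11R)-11-hydroxy-11-[(2R,4S,5R,6R)-4-hydroxy-5-methyl-6-[(1E)-prop-1-en-1-yl]oxan-2-yl]-3,5,7-trimethylundeca-1,3,7,9-tetraen-1-yl]-5,6-dihydro-2H-pyran-2-one | C/C=C/[C@H]1O[C@@H]([C@H](O)/C=C/C=C(\C)C[C@@H](C)/C=C(C)\C=C\[C@@H]2CC=CC(=O)O2)C[C@H](O)[C@H]1C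
F4 | step 19 | (6S)-6-[(1E,3Z,5R,7E,9E)-11-[(2R,4S,5R,6R)-4-hydroxy-5-methyl-6-[(1E)-prop-1-en-1-yl]oxan-2-yl]-3,5,7-trimethyl-11-oxoundeca-1,3,7,9-tetraen-1-yl]-5,6-dihydro-2H-pyran-2-one | C/C=C/[C@H]1O[C@@H](C(=O)/C=C/C=C(\C)C[C@@H](C)/C=C(C)\C=C\[C@@H]2CC=CC(=O)O2)C[C@H](O)[C@H]1C
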